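**Retrosynthetic overview**
- C3–CH2CO2H bond: Lewis-acid-mediated (Mukaiyama-type) addition of ketene bis(trimethylsilyl) acetal to the cyclic peroxycarbenium ion of a 1,2-dioxolan-3-ol; this sets C3.
- O–C5 bond and the only ring: organocatalytic asymmetric hydroperoxidation of an (E)-β-methyl-β-alkyl enone with H2O2, then spontaneous peroxyhemiketal closure; this sets C5 and forms the 1,2-dioxolane.
- Enone: zirconium-catalysed methylalumination of a terminal alkyne, then acylation with acetyl chloride.
- (E,E,E)-Triene: Julia–Kocienski olefination of an undecynyl tetrazolyl sulfone with (2E,4E)-hepta-2,4-dienal, installed first and carried through.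

Assumption: the sense of induction in step 5 is taken to follow that of the quinine-derived primary amine with β-monosubstituted (E)-enones; if the first enantiomer analysis shows the 5S series, the quinidine-derived pseudoenantiomer is used under otherwise identical conditions.

**Route**

Step 1
Reactants: 1 undec-10-yn-1-ol
Product: 2 1-phenyl-5-(undec-10-yn-1-ylsulfanyl)-1H-tetrazole
Conditions: 1-phenyl-1H-tetrazole-5-thiol (1.2 equiv), PPh3, DIAD, THF, 0 °C → rt
Reagents that add atoms: 1-phenyl-1H-tetrazole-5-thiol, Sc1nnnn1-c1ccccc1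
Why: Mitsunobu reaction, an SN2 displacement of the activated primary alcohol by the acidic heteroaryl thiol, with the terminal alkyne inert.

Step 2
Reactants: 2 1-phenyl-5-(undec-10-yn-1-ylsulfanyl)-1H-tetrazole
Product: 4 1-phenyl-5-(undec-10-yn-1-ylsulfonyl)-1H-tetrazole, via sulfoxide 3 (not isolated)
Conditions: 30 % H2O2 (6 equiv), (NH4)6Mo7O24·4H2O (10 mol %), EtOH, 0 °C → rt
Reagents that add atoms: hydrogen peroxide, OO
Why: Molybdate-catalysed peroxide oxidation of the sulfide to the sulfone, which leaves the terminal alkyne untouched.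

Step 3
Reactants: 4 1-phenyl-5-(undec-10-yn-1-ylsulfonyl)-1H-tetrazole; 5 (2E,4E)-hepta-2,4-dienal
Product: 7 (11E,13E,15E)-octadeca-11,13,15-trien-1-yne, via potassium sulfonyl carbanion 6 (not isolated)
Conditions: KN(SiMe3)2 (1.05 equiv), DME, −60 °C, 30 min; then 5 (1.2 equiv), −60 °C → rt; aq NH4Cl
Reagents that add atoms: none
Why: Julia–Kocienski olefination, in which the metalated sulfone adds to the dienal and loses SO2 and tetrazolate to give the new C11=C12 bond E-selectively (potassium counter-ion, DME), while the two E alkenes of 5 are carried over unchanged and the less acidic alkyne C–H is not deprotonated.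

Step 4
Reactants: 7 (11E,13E,15E)-octadeca-11,13,15-trien-1-yne
Product: 9 (3E,13E,15E,17E)-4-methylicosa-3,13,15,17-tetraen-2-one, via alkenyldimethylalane 8 (not isolated)
Conditions: AlMe3 (2.5 equiv), Cp2ZrCl2 (25 mol %), CH2Cl2, 0 °C → rt; volatiles removed; then AcCl (3 equiv), Pd(PPh3)4 (5 mol %), THF, 0 °C → rt; aq Rochelle salt
Reagents that add atoms: trimethylaluminium, C[Al](C)C; acetyl chloride, CC(=O)Cl
Why: Negishi zirconium-catalysed carboalumination adds Me and Al syn across the terminal alkyne (methyl to the internal carbon), and the palladium-catalysed acylation of the alkenylalane proceeds with retention, so the chain ends up trans to the acetyl group (E); the internal triene does not carbometalate.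

Step 5
Reactants: 9 (3E,13E,15E,17E)-4-methylicosa-3,13,15,17-tetraen-2-one
Product: 11 (5R)-5-[(9E,11E,13E)-hexadeca-9,11,13-trien-1-yl]-3,5-dimethyl-1,2-dioxolan-3-ol, via β-hydroperoxy ketone 10 (not isolated)
Conditions: 9-amino-9-deoxy-epi-quinine (20 mol %), Cl3CCO2H (40 mol %), 50 % aq H2O2 (3 equiv), 1,4-dioxane, 30 °C, dark, 48 h
Reagents that add atoms: hydrogen peroxide, OO
Why: Proposed new method: the primary amine condenses with the methyl ketone of 9 to an s-trans iminium ion in which the fixed E geometry keeps the long chain anti and the methyl syn to the iminium carbon, so that H2O2 held by the protonated quinuclidine attacks one enantioface of the β-carbon and creates the tetrasubstituted C–OO centre (R), after which hydrolysis releases hydroperoxy ketone 10 and its closure to peroxyhemiketal 11 (the ring-forming event, C3 epimers in equilibrium) pulls the reversible addition forward; the closest known reaction type is the cinchona primary-amine-catalysed asymmetric hydroperoxidation of β-monosubstituted acyclic enones and epoxidation of 3-substituted cyclohexenones with H2O2, which has not been shown for acyclic β,β-disubstituted enones.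

Step 6
Reactants: 12 trimethylsilyl acetate
Product: 14 1,1-bis(trimethylsilyloxy)ethene (ketene bis(trimethylsilyl) acetal), via lithium enolate 13 (not isolated)
Conditions: LiN(iPr)2 (1.1 equiv), THF, −78 °C; then Me3SiCl (1.2 equiv), −78 °C → rt; filter, distil
Reagents that add atoms: chlorotrimethylsilane, C[Si](C)(C)Cl
Why: Standard silyl ketene acetal synthesis by O-silylation of the lithium ester enolate.

Step 7
Reactants: 11 (5R)-5-[(9E,11E,13E)-hexadeca-9,11,13-trien-1-yl]-3,5-dimethyl-1,2-dioxolan-3-ol; 14 1,1-bis(trimethylsilyloxy)ethene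
Product: 18 2-[(3S,5R)-5-[(9E,11E,13E)-hexadeca-9,11,13-trien-1-yl]-3,5-dimethyl-1,2-dioxolan-3-yl]acetic acid, via silyl peroxyketal 15 (not isolated), via peroxycarbenium triflate 16 (not isolated), via trimethylsilyl ester 17 (not isolated)
Conditions: 14 (3 equiv), CH2Cl2, 0 °C, 30 min; then 2,6-di-tert-butyl-4-methylpyridine (0.3 equiv), Me3SiOTf (0.5 equiv), −78 → −40 °C; pH 4 citrate buffer; silica gel, then HPLC to remove the C3 epimer
Reagents that add atoms: none
Why: Mukaiyama-type substitution through a peroxycarbenium ion (known for 3-alkoxy-1,2-dioxolanes with silyl ketene acetals), in which 14 silylates the hemiketal OH, Me3SiOTf ionises 15 to 16, and a second molecule of 14 attacks C3 on the face anti to the C16 chain at C5 to give 3S with only modest substrate control (about 1:1 to 2:1 expected, the 3R epimer being separated), while C5 is untouched and the bis-silyl reagent releases the free acid on work-up.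

**Compound list**

1 | undec-10-yn-1-ol | C#CCCCCCCCCCO | starting material
2 | 1-phenyl-5-(undec-10-yn-1-ylsulfanyl)-1H-tetrazole | C#CCCCCCCCCCSc1nnnn1-c1ccccc1 | intermediate
3 | 1-phenyl-5-(undec-10-yn-1-ylsulfinyl)-1H-tetrazole (racemic) | C#CCCCCCCCCCS(=O)c1nnnn1-c1ccccc1 | intermediate (not isolated)
4 | 1-phenyl-5-(undec-10-yn-1-ylsulfonyl)-1H-tetrazole | C#CCCCCCCCCCS(=O)(=O)c1nnnn1-c1ccccc1 | intermediate
5 | (2E,4E)-hepta-2,4-dienal | CC/C=C/C=C/C=O | starting material
6 | potassium 1-[(1-phenyl-1H-tetrazol-5-yl)sulfonyl]undec-10-yn-1-ide | [K+].C#CCCCCCCCC[CH-]S(=O)(=O)c1nnnn1-c1ccccc1 | intermediate (not isolated)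
7 | (11E,13E,15E)-octadeca-11,13,15-trien-1-yne | C#CCCCCCCCC/C=C/C=C/C=C/CC | intermediate
8 | dimethyl[(1E,11E,13E,15E)-2-methyloctadeca-1,11,13,15-tetraen-1-yl]alane | CC/C=C/C=C/C=C/CCCCCCCC/C(C)=C/[Al](C)C | intermediate (not isolated)
9 | (3E,13E,15E,17E)-4-methylicosa-3,13,15,17-tetraen-2-one | CC/C=C/C=C/C=C/CCCCCCCC/C(C)=C/C(C)=O | intermediate
10 | (4R,13E,15E,17E)-4-hydroperoxy-4-methylicosa-13,15,17-trien-2-one | CC/C=C/C=C/C=C/CCCCCCCC[C@@](C)(OO)CC(C)=O | intermediate (not isolated)
11 | (5R)-5-[(9E,11E,13E)-hexadeca-9,11,13-trien-1-yl]-3,5-dimethyl-1,2-dioxolan-3-ol (C3 epimers) | CC/C=C/C=C/C=C/CCCCCCCC[C@]1(C)CC(C)(O)OO1 | intermediate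
12 | trimethylsilyl acetate | CC(=O)O[Si](C)(C)C | starting material
13 | lithium 1-(trimethylsilyloxy)ethen-1-olate | [Li+].C=C([O-])O[Si](C)(C)C | intermediate (not isolated)
14 | 1,1-bis(trimethylsilyloxy)ethene | C=C(O[Si](C)(C)C)O[Si](C)(C)C | intermediate
15 | {[(5R)-5-[(9E,11E,13E)-hexadeca-9,11,13-trien-1-yl]-3,5-dimethyl-1,2-dioxolan-3-yl]oxy}trimethylsilane (C3 epimers) | CC/C=C/C=C/C=C/CCCCCCCC[C@]1(C)CC(C)(O[Si](C)(C)C)OO1 | intermediate (not isolated)
16 | (5R)-5-[(9E,11E,13E)-hexadeca-9,11,13-trien-1-yl]-3,5-dimethyl-1,2-dioxolan-3-ylium trifluoromethanesulfonate | CC/C=C/C=C/C=C/CCCCCCCC[C@]1(C)C[C+](C)OO1.[O-]S(=O)(=O)C(F)(F)F | intermediate (not isolated)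
17 | trimethylsilyl 2-[(3S,5R)-5-[(9E,11E,13E)-hexadeca-9,11,13-trien-1-yl]-3,5-dimethyl-1,2-dioxolan-3-yl]acetate | CC/C=C/C=C/C=C/CCCCCCCC[C@]1(C)C[C@@](C)(CC(=O)O[Si](C)(C)C)OO1 | intermediate (not isolated)
18 | 2-[(3S,5R)-5-[(9E,11E,13E)-hexadeca-9,11,13-trien-1-yl]-3,5-dimethyl-1,2-dioxolan-3-yl]acetic acid | CC/C=C/C=C/C=C/CCCCCCCC[C@]1(C)C[C@@](C)(CC(=O)O)OO1 | target

**Count**

Total steps: 7. Longest linear sequence: 6 (steps 1, 2, 3, 4, 5, 7); step 6 makes reagent 14 in one step from 12.

**Three steps most likely to fail**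

Step 5 (the proposed new step). The risks are slow addition at the fully substituted β-carbon, E/Z scrambling of 9 through a dienamine (which would erode the ee), and Weitz–Scheffer closure to the epoxy ketone. The fallback uses known chemistry and sets out from 9. Non-asymmetric perhydrolysis of the enone, long known for mesityl-oxide-type β,β-disubstituted enones (50 % H2O2, catalytic NaOH, MeOH, −10 °C, short contact), gives the racemic 1,2-dioxolan-3-ol F1. This is taken through the conditions of step 7, passing in the flask through the racemic silyl peroxyketal F2, the racemic peroxycarbenium triflate F3 and the racemic trimethylsilyl ester F4, to the racemic trans acid F5. F5 is resolved by preparative HPLC on an amylose tris(3,5-dimethylphenylcarbamate) phase, and the fallback comes back to the route at 18.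

Step 7. The risks are the low facial bias at C3 (methyl versus a CH2 chain at C5) and the use of the free peroxyhemiketal with in-flask silylation. The fallback sets out from 11 and follows the stepwise, precedented sequence. Ketal exchange (MeOH, catalytic pyridinium p-toluenesulfonate, rt) gives the methyl peroxyketal F6. TiCl4 (1.1 equiv) and commercial 1-(tert-butyldimethylsilyloxy)-1-methoxyethene in CH2Cl2 at −78 °C give the methyl ester F7, whose C3 epimers are separated at the ester stage, where chromatography is easier than for the acids. Saponification (LiOH, THF/H2O, 0 °C) then comes back to the route at 18.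

Step 4. The risk is that acetyl chloride with aluminium Lewis acids attacks or isomerises the conjugated triene, or that methyl transfer competes. The fallback sets out from 7. The same zirconium-catalysed carboalumination to 8 is quenched with I2 (THF, −30 °C) to give the (E)-alkenyl iodide F8. Nozaki–Hiyama–Kishi addition to acetaldehyde (CrCl2, 1 mol % NiCl2, DMF, rt) gives the allylic alcohol F9. MnO2 in CH2Cl2 oxidises it, and the fallback comes back to the route at 9.

**Further compounds**

F1 | step 5 | racemic 5-[(9E,11E,13E)-hexadeca-9,11,13-trien-1-yl]-3,5-dimethyl-1,2-dioxolan-3-ol | CC/C=C/C=C/C=C/CCCCCCCCC1(C)CC(C)(O)OO1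
F2 | step 5 | racemic {[5-[(9E,11E,13E)-hexadeca-9,11,13-trien-1-yl]-3,5-dimethyl-1,2-dioxolan-3-yl]oxy}trimethylsilane | CC/C=C/C=C/C=C/CCCCCCCCC1(C)CC(C)(O[Si](C)(C)C)OO1
F3 | step 5 | racemic 5-[(9E,11E,13E)-hexadeca-9,11,13-trien-1-yl]-3,5-dimethyl-1,2-dioxolan-3-ylium trifluoromethanesulfonate | CC/C=C/C=C/C=C/CCCCCCCCC1(C)C[C+](C)OO1.[O-]S(=O)(=O)C(F)(F)F
F4 | step 5 | racemic trimethylsilyl 2-[(3S*,5R*)-5-[(9E,11E,13E)-hexadeca-9,11,13-trien-1-yl]-3,5-dimethyl-1,2-dioxolan-3-yl]acetate | CC/C=C/C=C/C=C/CCCCCCCC[C@]1(C)C[C@@](C)(CC(=O)O[Si](C)(C)C)OO1.CC/C=C/C=C/C=C/CCCCCCCC[C@@]1(C)C[C@](C)(CC(=O)O[Si](C)(C)C)OO1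
F5 | step 5 | racemic 2-[(3S*,5R*)-5-[(9E,11E,13E)-hexadeca-9,11,13-trien-1-yl]-3,5-dimethyl-1,2-dioxolan-3-yl]acetic acid | CC/C=C/C=C/C=C/CCCCCCCC[C@]1(C)C[C@@](C)(CC(=O)O)OO1.CC/C=C/C=C/C=C/CCCCCCCC[C@@]1(C)C[C@](C)(CC(=O)O)OO1
F6 | step 7 | (5R)-5-[(9E,11E,13E)-hexadeca-9,11,13-trien-1-yl]-3-methoxy-3,5-dimethyl-1,2-dioxolane (C3 epimers) | CC/C=C/C=C/C=C/CCCCCCCC[C@]1(C)CC(C)(OC)OO1
F7 | step 7 | methyl 2-[(3S,5R)-5-[(9E,11E,13E)-hexadeca-9,11,13-trien-1-yl]-3,5-dimethyl-1,2-dioxolan-3-yl]acetate | CC/C=C/C=C/C=C/CCCCCCCC[C@]1(C)C[C@@](C)(CC(=O)OC)OO1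
F8 | step 4 | (1E,11E,13E,15E)-1-iodo-2-methyloctadeca-1,11,13,15-tetraene | CC/C=C/C=C/C=C/CCCCCCCC/C(C)=C/I
F9 | step 4 | (3E,13E,15E,17E)-4-methylicosa-3,13,15,17-tetraen-2-ol (racemic) | CC/C=C/C=C/C=C/CCCCCCCC/C(C)=C/C(C)O
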